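**Retrosynthetic overview**

1. The chromone C2–C5' aryl bond is cut last: Suzuki–Miyaura coupling of a C5' pinacol boronate with a 2-chloro-5-hydroxy-7-silyloxychromone, then one fluoride step that removes both silyl groups.
2. The C(CH3)2OH group on C2' is traced back to a methyl ester (two methyl additions), and the boronate to an aryl bromide.
3. Feature that carries the strategy: C3' is a benzylic carbinol on arene carbon C3a', ortho to the ring oxygen O1' on C7a', and C2' bears a carbon that can be an ester. O1'–C7a'–C3a'–C3' is therefore a salicylaldehyde and C2' the single carbon of an ester-stabilised sulfonium ylide; a (4+1) annulation forms C2'–C3' and O1'–C2', closes the dihydrofuran ring and sets both stereocentres.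
4. Precursors: 5-bromo-3-prenylsalicylaldehyde by O-allylation, aromatic Claisen rearrangement and cross-metathesis (regiospecific, unlike direct C-prenylation of the phenoxide); the C2-symmetric sulfonium salt from enantiopure hexane-2,5-diol.
5. Ring order: dihydrofuran ring (step 7); pyranone ring of the chromone in a separate branch (step 11); the two halves are joined in step 13.

Key step: step 7

Remarks on the chemistry:
- Primed locants (O1', C2', C3', C3a', C4'–C7', C7a') refer to the 2,3-dihydrobenzofuran unit, unprimed ones to the chromone.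
- The sense of induction is not established; the enantiomer of the sulfonium salt that delivers the (2R,3R) annulation product is fixed in a first screen, either one being made from the corresponding hexane-2,5-diol with no other change.

**Route**

Step 1
Reactants: 1 5-bromosalicylaldehyde; 2 allyl bromide
Product: 3 2-(allyloxy)-5-bromobenzaldehyde
Conditions: K2CO3, DMF, rt
Reagents that add atoms: none
Why: Williamson ether synthesis; the acidic salicylaldehyde phenoxide should be O-alkylated cleanly by the allylic bromide.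

Step 2
Reactants: 3 2-(allyloxy)-5-bromobenzaldehyde
Product: 5 3-allyl-5-bromo-2-hydroxybenzaldehyde, via dienone 4 (not isolated)
Conditions: neat, N2, 195 °C
Reagents that add atoms: none
Why: Aromatic Claisen rearrangement; the [3,3] shift can only reach the one free ortho carbon (C3), and dienone 4 tautomerises to the phenol.

Step 3
Reactants: 5 3-allyl-5-bromo-2-hydroxybenzaldehyde; 6 2-methylbut-2-ene
Product: 7 5-bromo-2-hydroxy-3-(3-methylbut-2-enyl)benzaldehyde
Conditions: second-generation Grubbs catalyst (SIMes)(PCy3)Cl2Ru=CHPh (3 mol %), 2-methylbut-2-ene (excess), CH2Cl2, 40 °C, sealed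
Reagents that add atoms: none
Why: Olefin cross-metathesis; the terminal allyl CH2 is exchanged for the isopropylidene of the excess alkene with loss of propene, and the ruthenium carbene tolerates phenol, aldehyde and aryl bromide.

Step 4
Reactants: 8 hexane-2,5-diol (C2-symmetric, enantiopure)
Product: 9 hexane-2,5-diyl dimethanesulfonate (C2-symmetric)
Conditions: MsCl, Et3N, CH2Cl2, 0 °C
Reagents that add atoms: methanesulfonyl chloride, CS(=O)(=O)Cl
Why: Sulfonylation at oxygen; no C–O bond is broken, so both stereocentres are retained.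

Step 5
Reactants: 9 hexane-2,5-diyl dimethanesulfonate (C2-symmetric)
Product: 11 trans-2,5-dimethylthiolane, via thiolate mesylate 10 (not isolated)
Conditions: Na2S·9H2O, DMSO, rt
Reagents that add atoms: sodium sulfide Na2S, [Na+].[Na+].[S-2]
Why: Double SN2 displacement by sulfide, intermolecular and then 5-exo-tet, inverts both carbons and should turn the C2-symmetric dimesylate into the trans thiolane.

Step 6
Reactants: 11 trans-2,5-dimethylthiolane; 12 methyl bromoacetate
Product: 13 trans-1-(2-methoxy-2-oxoethyl)-2,5-dimethylthiolan-1-ium bromide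
Conditions: acetone, rt, 48 h
Reagents that add atoms: none
Why: S-alkylation of the sulfide by the activated bromide; the two sulfur lone pairs are homotopic in the C2-symmetric thiolane, so a single salt without a sulfur stereocentre should form.

Step 7
Reactants: 7 5-bromo-2-hydroxy-3-(3-methylbut-2-enyl)benzaldehyde; 13 trans-1-(2-methoxy-2-oxoethyl)-2,5-dimethylthiolan-1-ium bromide (enantiomer matched to the required (2R,3R) configuration of 16)
Product: 16 methyl (2R,3R)-5-bromo-3-hydroxy-7-(3-methylbut-2-enyl)-2,3-dihydro-1-benzofuran-2-carboxylate, via sulfonium ylide 14 (not isolated), via trans-glycidic ester 15 (not isolated)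
Conditions: 13 (1.2 equiv), K2CO3 (1.5 equiv), MeCN, −20 → 0 °C
Reagents that add atoms: none
Why: Proposed new method: carbonate gives the phenoxide of 7 and, reversibly, ester-stabilised ylide 14, whose carbon adds to the aldehyde (C2'–C3' bond); the anti betaine loses thiolane 11 in a 3-exo-tet closure to trans-glycidic ester 15, and the ortho phenoxide then attacks C2' from the rear of the C2'–O bond (attack at C3' would need a four-membered ring), forming O1'–C2' with inversion. The dihydrofuran ring thus closes by an intramolecular SN2 opening of the oxirane in the 5-endo mode, the same closure that operates when salicylaldehydes react with achiral sulfur ylides. The closest known chemistry is that racemic (4+1) annulation of sulfur ylides with salicylaldehydes and their imines to trans-2,3-dihydrobenzofuran-3-ols and 3-amines, together with chiral-sulfide-mediated Corey–Chaykovsky epoxidation; the untested element is the transfer of chirality from a sulfonium salt in this annulation. C3' is fixed when the betaine closes, under control of the C2-symmetric thiolane (its two sulfur faces are equivalent, so only one ylide exists, and the ring methyl groups should make the two diastereomeric anti betaines close at different rates); C2' is fixed in the same closure and inverted once by the phenoxide, which places the C3' hydroxyl trans to the ester, i.e. (2R,3R). The step needs ylide C-attack to outrun O-alkylation of the phenoxide by 13 (which would open a racemic alkylation–aldol channel), the anti betaine to be funnelled to the trans epoxide, and the product to escape E1cB dehydration to the benzofuran; the reversibility of betaine formation, the phenoxide held next to the new epoxide, and the mild base at or below 0 °C serve these three needs.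

Step 8
Reactants: 16 methyl (2R,3R)-5-bromo-3-hydroxy-7-(3-methylbut-2-enyl)-2,3-dihydro-1-benzofuran-2-carboxylate
Product: 17 methyl (2R,3R)-5-bromo-3-[tert-butyl(dimethyl)silyl]oxy-7-(3-methylbut-2-enyl)-2,3-dihydro-1-benzofuran-2-carboxylate
Conditions: TBSOTf, 2,6-lutidine, CH2Cl2, −78 → 0 °C
Reagents that add atoms: tert-butyldimethylsilyl trifluoromethanesulfonate, CC(C)(C)[Si](C)(C)OS(=O)(=O)C(F)(F)F
Why: Silyl ether formation with a hindered, weakly basic amine should cap the C3' hydroxyl without E1cB elimination or epimerisation at C2', and blocks retro-aldol ring opening in the next step.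

Step 9
Reactants: 17 methyl (2R,3R)-5-bromo-3-[tert-butyl(dimethyl)silyl]oxy-7-(3-methylbut-2-enyl)-2,3-dihydro-1-benzofuran-2-carboxylate
Product: 19 2-[(2R,3R)-5-bromo-3-[tert-butyl(dimethyl)silyl]oxy-7-(3-methylbut-2-enyl)-2,3-dihydro-1-benzofuran-2-yl]propan-2-ol, via methyl ketone 18 (not isolated)
Conditions: MeMgBr (4 equiv), anhydrous CeCl3, THF, −78 → 0 °C
Reagents that add atoms: methylmagnesium bromide, C[Mg]Br
Why: Double Grignard addition to the ester through ketone 18; the weakly basic cerium-modified reagent should add faster than it deprotonates C2', so the C2' configuration is kept and the aryl bromide is untouched.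

Step 10
Reactants: 19 2-[(2R,3R)-5-bromo-3-[tert-butyl(dimethyl)silyl]oxy-7-(3-methylbut-2-enyl)-2,3-dihydro-1-benzofuran-2-yl]propan-2-ol
Product: 20 2-[(2R,3R)-3-[tert-butyl(dimethyl)silyl]oxy-7-(3-methylbut-2-enyl)-5-(4,4,5,5-tetramethyl-1,3,2-dioxaborolan-2-yl)-2,3-dihydro-1-benzofuran-2-yl]propan-2-ol
Conditions: bis(pinacolato)diboron, Pd(dppf)Cl2 (5 mol %), KOAc, 1,4-dioxane, 85 °C
Reagents that add atoms: bis(pinacolato)diboron, CC1(C)OB(OC1(C)C)B1OC(C)(C)C(C)(C)O1
Why: Miyaura borylation of an unhindered aryl bromide; the weak acetate base should leave the free tertiary alcohol, the silyl ether and the prenyl group alone.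

Step 11
Reactants: 21 phloroglucinol; 22 3,3-dichloroacrylic acid
Product: 24 2-chloro-5,7-dihydroxy-4H-chromen-4-one, via dichlorovinyl ketone 23 (not isolated)
Conditions: P2O5/MeSO3H (1:10 w/w), 60 °C; poured onto ice
Reagents that add atoms: none
Why: Friedel–Crafts acylation of the symmetric triphenol gives β,β-dichlorovinyl ketone 23, whose ortho hydroxyl adds to the dichlorinated carbon (6-endo oxa-Michael) and loses HCl, the same acylation–ring closure logic by which phenols and 3,3-dimethylacrylic acid give chromanones.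

Step 12
Reactants: 24 2-chloro-5,7-dihydroxy-4H-chromen-4-one
Product: 25 2-chloro-5-hydroxy-7-[tri(propan-2-yl)silyl]oxy-4H-chromen-4-one
Conditions: TIPSOTf (1.05 equiv), 2,6-lutidine, CH2Cl2, −40 → 0 °C
Reagents that add atoms: triisopropylsilyl trifluoromethanesulfonate, CC(C)[Si](C(C)C)(C(C)C)OS(=O)(=O)C(F)(F)F
Why: Selective silylation of the free, more acidic 7-hydroxyl; the 5-hydroxyl is hydrogen-bonded to the C4 carbonyl, and the hindered base should not displace the C2 chloride.

Step 13
Reactants: 20 2-[(2R,3R)-3-[tert-butyl(dimethyl)silyl]oxy-7-(3-methylbut-2-enyl)-5-(4,4,5,5-tetramethyl-1,3,2-dioxaborolan-2-yl)-2,3-dihydro-1-benzofuran-2-yl]propan-2-ol; 25 2-chloro-5-hydroxy-7-[tri(propan-2-yl)silyl]oxy-4H-chromen-4-one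
Product: 26 2-[(2R,3R)-3-[tert-butyl(dimethyl)silyl]oxy-2-(2-hydroxypropan-2-yl)-7-(3-methylbut-2-enyl)-2,3-dihydro-1-benzofuran-5-yl]-5-hydroxy-7-[tri(propan-2-yl)silyl]oxy-4H-chromen-4-one
Conditions: Pd(dppf)Cl2 (5 mol %), K3PO4, 1,4-dioxane/H2O (10:1), 70 °C
Reagents that add atoms: none
Why: Suzuki–Miyaura coupling; the C2–Cl bond of the chromone is a vinylogous acyl chloride that should undergo oxidative addition readily, and any 7-O-desilylated product converges in the last step.

Step 14
Reactants: 26 2-[(2R,3R)-3-[tert-butyl(dimethyl)silyl]oxy-2-(2-hydroxypropan-2-yl)-7-(3-methylbut-2-enyl)-2,3-dihydro-1-benzofuran-5-yl]-5-hydroxy-7-[tri(propan-2-yl)silyl]oxy-4H-chromen-4-one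
Product: 27 5,7-dihydroxy-2-[(2R,3R)-3-hydroxy-2-(2-hydroxypropan-2-yl)-7-(3-methylbut-2-enyl)-2,3-dihydro-1-benzofuran-5-yl]-4H-chromen-4-one
Conditions: TBAF (3 equiv), THF, 0 °C → rt
Reagents that add atoms: none
Why: Fluoride-mediated desilylation should cleave the aryl triisopropylsilyl ether and the secondary tert-butyldimethylsilyl ether under non-acidic conditions, which the acid-labile benzylic C3' carbinol requires; no stereocentre is touched.

**Compound list**

1 | 5-bromosalicylaldehyde | O=Cc1cc(Br)ccc1O | starting material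
2 | allyl bromide | C=CCBr | starting material
3 | 2-(allyloxy)-5-bromobenzaldehyde | C=CCOc1ccc(Br)cc1C=O | intermediate
4 | 6-allyl-4-bromo-2-formylcyclohexa-2,4-dien-1-one (racemic, Claisen dienone) | C=CCC1C=C(Br)C=C(C=O)C1=O | intermediate
5 | 3-allyl-5-bromo-2-hydroxybenzaldehyde | C=CCc1cc(Br)cc(C=O)c1O | intermediate
6 | 2-methylbut-2-ene | CC=C(C)C | starting material
7 | 5-bromo-2-hydroxy-3-(3-methylbut-2-enyl)benzaldehyde | CC(C)=CCc1cc(Br)cc(C=O)c1O | intermediate
8 | hexane-2,5-diol (C2-symmetric, enantiopure; stereocentres of 8–11, 13 and 14 left unspecified in the SMILES) | CC(O)CCC(C)O | starting material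
9 | hexane-2,5-diyl dimethanesulfonate (C2-symmetric) | CC(OS(C)(=O)=O)CCC(C)OS(C)(=O)=O | intermediate
10 | sodium anti-5-(methanesulfonyloxy)hexane-2-thiolate | CC([S-])CCC(C)OS(C)(=O)=O.[Na+] | intermediate
11 | trans-2,5-dimethylthiolane | CC1CCC(C)S1 | intermediate
12 | methyl bromoacetate | COC(=O)CBr | starting material
13 | trans-1-(2-methoxy-2-oxoethyl)-2,5-dimethylthiolan-1-ium bromide | CC1CCC(C)[S+]1CC(=O)OC.[Br-] | intermediate
14 | trans-2,5-dimethylthiolan-1-ium-1-yl (methoxycarbonyl)methanide (sulfonium ylide) | CC1CCC(C)[S+]1[CH-]C(=O)OC | intermediate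
15 | methyl (2S,3R)-3-[5-bromo-2-hydroxy-3-(3-methylbut-2-enyl)phenyl]oxirane-2-carboxylate (present as its potassium phenoxide) | COC(=O)[C@H]1O[C@@H]1c1cc(Br)cc(CC=C(C)C)c1O | intermediate
16 | methyl (2R,3R)-5-bromo-3-hydroxy-7-(3-methylbut-2-enyl)-2,3-dihydro-1-benzofuran-2-carboxylate | CC(C)=CCc1cc(Br)cc2c1O[C@@H](C(=O)OC)[C@@H]2O | intermediate
17 | methyl (2R,3R)-5-bromo-3-[tert-butyl(dimethyl)silyl]oxy-7-(3-methylbut-2-enyl)-2,3-dihydro-1-benzofuran-2-carboxylate | CC(C)=CCc1cc(Br)cc2c1O[C@@H](C(=O)OC)[C@@H]2O[Si](C)(C)C(C)(C)C | intermediate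
18 | 1-[(2R,3R)-5-bromo-3-[tert-butyl(dimethyl)silyl]oxy-7-(3-methylbut-2-enyl)-2,3-dihydro-1-benzofuran-2-yl]ethanone | CC(C)=CCc1cc(Br)cc2c1O[C@@H](C(C)=O)[C@@H]2O[Si](C)(C)C(C)(C)C | intermediate
19 | 2-[(2R,3R)-5-bromo-3-[tert-butyl(dimethyl)silyl]oxy-7-(3-methylbut-2-enyl)-2,3-dihydro-1-benzofuran-2-yl]propan-2-ol | CC(C)=CCc1cc(Br)cc2c1O[C@@H](C(C)(C)O)[C@@H]2O[Si](C)(C)C(C)(C)C | intermediate
20 | 2-[(2R,3R)-3-[tert-butyl(dimethyl)silyl]oxy-7-(3-methylbut-2-enyl)-5-(4,4,5,5-tetramethyl-1,3,2-dioxaborolan-2-yl)-2,3-dihydro-1-benzofuran-2-yl]propan-2-ol | CC(C)=CCc1cc(B3OC(C)(C)C(C)(C)O3)cc2c1O[C@@H](C(C)(C)O)[C@@H]2O[Si](C)(C)C(C)(C)C | intermediate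
21 | phloroglucinol (benzene-1,3,5-triol) | Oc1cc(O)cc(O)c1 | starting material
22 | 3,3-dichloroacrylic acid | OC(=O)C=C(Cl)Cl | starting material
23 | 3,3-dichloro-1-(2,4,6-trihydroxyphenyl)prop-2-en-1-one | O=C(C=C(Cl)Cl)c1c(O)cc(O)cc1O | intermediate
24 | 2-chloro-5,7-dihydroxy-4H-chromen-4-one | O=c1cc(Cl)oc2cc(O)cc(O)c12 | intermediate
25 | 2-chloro-5-hydroxy-7-[tri(propan-2-yl)silyl]oxy-4H-chromen-4-one | O=c1cc(Cl)oc2cc(O[Si](C(C)C)(C(C)C)C(C)C)cc(O)c12 | intermediate
26 | 2-[(2R,3R)-3-[tert-butyl(dimethyl)silyl]oxy-2-(2-hydroxypropan-2-yl)-7-(3-methylbut-2-enyl)-2,3-dihydro-1-benzofuran-5-yl]-5-hydroxy-7-[tri(propan-2-yl)silyl]oxy-4H-chromen-4-one | CC(C)=CCc1cc(-c2cc(=O)c3c(O)cc(O[Si](C(C)C)(C(C)C)C(C)C)cc3o2)cc2c1O[C@@H](C(C)(C)O)[C@@H]2O[Si](C)(C)C(C)(C)C | intermediate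
27 | 5,7-dihydroxy-2-[(2R,3R)-3-hydroxy-2-(2-hydroxypropan-2-yl)-7-(3-methylbut-2-enyl)-2,3-dihydro-1-benzofuran-5-yl]-4H-chromen-4-one | CC(C)=CCc1cc(-c2cc(=O)c3c(O)cc(O)cc3o2)cc2c1O[C@@H](C(C)(C)O)[C@@H]2O | target

**Step count**

Total: 14 steps. Longest linear sequence: 9 steps (1, 2, 3, 7, 8, 9, 10, 13, 14).

**Steps most likely to fail**

1. Step 7 (proposed new method). Betaine formation from an ester-stabilised ylide is reversible, so the two diastereomeric anti betaines may close at similar rates and the enantioselectivity may be poor. The phenoxide may also be O-alkylated by the sulfonium salt and then cyclise by a racemic aldol, and the product may dehydrate to the benzofuran by E1cB elimination.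
 Fallback, by known chemistry, from 7 back to 16. Aldehyde 7 is O-alkylated with methyl bromoacetate 12 (K2CO3, acetone, rt) to methyl 2-[4-bromo-2-formyl-6-(3-methylbut-2-enyl)phenoxy]acetate F1. A substoichiometric amount of KOtBu in THF at −20 °C should close F1 by a reversible intramolecular aldol addition to the racemic trans hydroxy ester F2, the trans isomer being the more stable one. Lipase-catalysed kinetic resolution (Candida antarctica lipase B, vinyl acetate, tert-butyl methyl ether, 30 °C) should then acetylate one enantiomer only. By the Kazlauskas model this is expected to be the (2S,3S) alcohol, which gives methyl (2S,3S)-3-acetoxy-5-bromo-7-(3-methylbut-2-enyl)-2,3-dihydro-1-benzofuran-2-carboxylate F3; the unreacted alcohol, separated by chromatography, is 16.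

2. Step 9. The organometallic may deprotonate C2' instead of adding, which would lead to β-elimination of the silyloxy group with aromatisation to the benzofuran-2-carboxylate, or to epimerisation at C2' at the ketone stage.
 Fallback, from 16 back to 19, reversing the order of protection and addition. Unprotected 16 is treated with MeMgBr (5 equiv)/CeCl3 in THF at −78 °C. The C3' oxygen is then a metal alkoxide that cannot leave, and (2R,3R)-5-bromo-2-(2-hydroxypropan-2-yl)-7-(3-methylbut-2-enyl)-2,3-dihydro-1-benzofuran-3-ol F4 should result. TBSCl/imidazole in DMF then silylates only the secondary benzylic hydroxyl, the tertiary one being too hindered, and gives 19.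

3. Step 13. The aqueous base may hydrolyse the C2–Cl bond of the chromone (to the 4-hydroxycoumarin) faster than transmetalation, the boronate may protodeboronate, and the 7-O-silyl group may be lost early and leave a deactivated phenoxide.
 Fallback, from 19 back to 26, changing to a base-free coupling. Bromide 19 is stannylated with hexamethylditin (Pd(PPh3)4, toluene, 100 °C) to 2-[(2R,3R)-3-[tert-butyl(dimethyl)silyl]oxy-7-(3-methylbut-2-enyl)-5-(trimethylstannyl)-2,3-dihydro-1-benzofuran-2-yl]propan-2-ol F5. Stille coupling of F5 with 25 (Pd(PPh3)4, CuI, DMF, 60 °C) should give 26 without any hydroxide or phosphate present.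

**Further compounds**

F1 | step 7 | methyl 2-[4-bromo-2-formyl-6-(3-methylbut-2-enyl)phenoxy]acetate | COC(=O)COc1c(C=O)cc(Br)cc1CC=C(C)C
F2 | step 7 | racemic trans-methyl 5-bromo-3-hydroxy-7-(3-methylbut-2-enyl)-2,3-dihydro-1-benzofuran-2-carboxylate (1:1 mixture of the (2R,3R) and (2S,3S) enantiomers) | CC(C)=CCc1cc(Br)cc2c1O[C@@H](C(=O)OC)[C@@H]2O.CC(C)=CCc1cc(Br)cc2c1O[C@H](C(=O)OC)[C@H]2O
F3 | step 7 | methyl (2S,3S)-3-acetoxy-5-bromo-7-(3-methylbut-2-enyl)-2,3-dihydro-1-benzofuran-2-carboxylate | CC(C)=CCc1cc(Br)cc2c1O[C@H](C(=O)OC)[C@H]2OC(C)=O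
F4 | step 9 | (2R,3R)-5-bromo-2-(2-hydroxypropan-2-yl)-7-(3-methylbut-2-enyl)-2,3-dihydro-1-benzofuran-3-ol | CC(C)=CCc1cc(Br)cc2c1O[C@@H](C(C)(C)O)[C@@H]2O
F5 | step 13 | 2-[(2R,3R)-3-[tert-butyl(dimethyl)silyl]oxy-7-(3-methylbut-2-enyl)-5-(trimethylstannyl)-2,3-dihydro-1-benzofuran-2-yl]propan-2-ol | CC(C)=CCc1cc([Sn](C)(C)C)cc2c1O[C@@H](C(C)(C)O)[C@@H]2O[Si](C)(C)C(C)(C)C
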